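**Retrosynthetic overview**
- The target comes from a tribenzyl-protected (E)-alkene by one hydrogenation that saturates C3'=C4' and removes all three benzyl groups.
- That alkene is cut at C3'=C4' (cross-metathesis) into an aryl C4 allylic acetate and (R)-undec-10-en-2-yl acetate.
- Key disconnection: the C2'–OAc bond of the allylic acetate, made directly by an enantioselective, branch-selective allylic C–H acetoxylation of a but-3-enyl arene. The arene comes from perbenzylated orsellinic acid by lateral lithiation and allylation.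
- The C12' acetate centre is bought as (R)-propylene oxide and extended with an octenyl Grignard reagent.
- No ring is formed; the only ring (the arene) comes from orsellinic acid.

Assumption: the target is read as 2-[(2R,12R)-2,12-bis(acetyloxy)tridecyl]-4,6-dihydroxybenzoic acid, and orsellinic acid, 8-bromooct-1-ene and (R)-propylene oxide are taken as acceptable commercial starting materials.

**Route**

Step 1
Reactants: 1 orsellinic acid (2,4-dihydroxy-6-methylbenzoic acid)
Product: 2 benzyl 2,4-bis(benzyloxy)-6-methylbenzoate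
Conditions: BnBr (3.6 equiv), K2CO3 (4.5 equiv), DMF, 60 °C
Reagents that add atoms: benzyl bromide, BrCc1ccccc1
Why: Base-mediated SN2 O-benzylation (carboxylate alkylation plus Williamson etherification); warming is needed for the hydrogen-bonded 2-hydroxyl, and no stereocentre is involved.

Step 2
Reactants: 2 benzyl 2,4-bis(benzyloxy)-6-methylbenzoate
Product: 4 benzyl 2,4-bis(benzyloxy)-6-(but-3-en-1-yl)benzoate, via benzylic organolithium 3 (not isolated)
Conditions: LiN(iPr)2 (1.15 equiv, commercial solution), THF, −78 °C; then allyl bromide (1.5 equiv), −78 → −40 °C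
Reagents that add atoms: allyl bromide, C=CCBr
Why: Lateral lithiation of an ortho-toluate gives an ester-stabilised benzylic anion that is allylated by SN2 at −78 °C, where the doubly ortho-shielded benzyl ester resists self-condensation.

Step 3
Reactants: 4 benzyl 2,4-bis(benzyloxy)-6-(but-3-en-1-yl)benzoate
Product: 5 benzyl 2-[(2S)-2-(acetyloxy)but-3-en-1-yl]-4,6-bis(benzyloxy)benzoate
Conditions: Pd(OAc)2 (10 mol%), chiral sulfoxide–oxazoline ligand L* (12 mol%; (4S)-4-tert-butyl-2-{2-[(S)-(4-methylphenyl)sulfinyl]phenyl}-4,5-dihydro-1,3-oxazole or its mirror image, whichever gives the 2S acetate), 1,4-benzoquinone (2 equiv), AcOH (4 equiv), 1,4-dioxane, 4 Å MS, 45 °C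
Reagents that add atoms: acetic acid, CC(=O)O
Why: Proposed new method: enantioselective, branch-selective intermolecular allylic C–H acetoxylation with a new catalyst design; Pd(OAc)2 bound to the chiral sulfoxide–oxazoline cleaves the allylic C2–H bond (sulfoxide-assisted, acetate as internal base) to give a π-allyl complex of divalent palladium, benzoquinone then displaces the hemilabile sulfoxide arm and triggers inner-sphere C–O reductive elimination of the bound acetate at the internal allyl terminus while the oxazoline is still on the metal, so the ligand decides which allyl face meets acetate and sets C2 as S (this becomes 2R in the target once the vinyl group is part of the saturated chain), and the zerovalent palladium released is returned to Pd(OAc)2 by benzoquinone and AcOH; the closest known reaction types are the racemic branched allylic C–H acetoxylation of terminal alkenes with Pd(OAc)2, a bis-sulfoxide and benzoquinone, its modestly selective variant with a chiral Lewis acid co-catalyst, and the enantioselective intramolecular allylic C–H oxidation to isochromans with Pd(OAc)2 and sulfoxide–oxazoline ligands.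

Step 4
Reactants: 6 8-bromooct-1-ene, 7 (R)-2-methyloxirane ((R)-propylene oxide)
Product: 10 (2R)-undec-10-en-2-yl acetate, via oct-7-enylmagnesium bromide 8 (not isolated), via bromomagnesium undecenolate 9 (not isolated)
Conditions: Mg, THF, rt; CuI (5 mol%), 7 (1.2 equiv), −30 → 0 °C; then Ac2O (1.5 equiv), DMAP (5 mol%), 0 °C → rt
Reagents that add atoms: acetic anhydride, CC(=O)OC(C)=O
Why: Grignard formation, then copper-catalysed SN2 opening of the terminal epoxide at its CH2 carbon (the stereocentre of 7 is not touched, so C2 stays R) and O-acetylation of the magnesium alkoxide in the same flask.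

Step 5
Reactants: 5 benzyl 2-[(2S)-2-(acetyloxy)but-3-en-1-yl]-4,6-bis(benzyloxy)benzoate, 10 (2R)-undec-10-en-2-yl acetate
Product: 11 benzyl 2-[(2S,3E,12R)-2,12-bis(acetyloxy)tridec-3-en-1-yl]-4,6-bis(benzyloxy)benzoate
Conditions: 10 (3 equiv), second-generation Hoveyda–Grubbs catalyst RuCl2(H2IMes)(=CH-C6H4-2-OiPr) (5 mol%), CH2Cl2, 40 °C
Reagents that add atoms: none
Why: Olefin cross-metathesis between the fast terminal alkene 10 (in excess) and the slower secondary allylic acetate 5 gives the E-configured disubstituted alkene with loss of ethene; both stereocentres are spectators.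

Step 6
Reactants: 11 benzyl 2-[(2S,3E,12R)-2,12-bis(acetyloxy)tridec-3-en-1-yl]-4,6-bis(benzyloxy)benzoate
Product: 12 2-[(2R,12R)-2,12-bis(acetyloxy)tridecyl]-4,6-dihydroxybenzoic acid
Conditions: H2 (1 atm), 10% Pd/C, EtOAc, rt
Reagents that add atoms: none
Why: Heterogeneous catalytic hydrogenation saturates C3=C4 (the C2 centre is untouched; its descriptor changes from S to R only because the priorities change) and hydrogenolysis removes the two benzyl ethers and the benzyl ester under neutral conditions that leave both acetates in place.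

**Compound list**

1 | orsellinic acid (2,4-dihydroxy-6-methylbenzoic acid) | Cc1cc(O)cc(O)c1C(=O)O | starting material
2 | benzyl 2,4-bis(benzyloxy)-6-methylbenzoate | Cc1cc(OCc2ccccc2)cc(OCc2ccccc2)c1C(=O)OCc1ccccc1 | intermediate
3 | benzyl 2,4-bis(benzyloxy)-6-(lithiomethyl)benzoate (benzylic organolithium) | [Li]Cc1cc(OCc2ccccc2)cc(OCc2ccccc2)c1C(=O)OCc1ccccc1 | intermediate
4 | benzyl 2,4-bis(benzyloxy)-6-(but-3-en-1-yl)benzoate | C=CCCc1cc(OCc2ccccc2)cc(OCc2ccccc2)c1C(=O)OCc1ccccc1 | intermediate
5 | benzyl 2-[(2S)-2-(acetyloxy)but-3-en-1-yl]-4,6-bis(benzyloxy)benzoate | CC(=O)O[C@H](C=C)Cc1cc(OCc2ccccc2)cc(OCc2ccccc2)c1C(=O)OCc1ccccc1 | intermediate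
6 | 8-bromooct-1-ene | C=CCCCCCCBr | starting material
7 | (R)-2-methyloxirane | C[C@@H]1CO1 | starting material
8 | oct-7-en-1-ylmagnesium bromide | C=CCCCCCC[Mg]Br | intermediate
9 | bromomagnesium (2R)-undec-10-en-2-olate | C=CCCCCCCC[C@@H](C)O[Mg]Br | intermediate
10 | (2R)-undec-10-en-2-yl acetate | C=CCCCCCCC[C@@H](C)OC(C)=O | intermediate
11 | benzyl 2-[(2S,3E,12R)-2,12-bis(acetyloxy)tridec-3-en-1-yl]-4,6-bis(benzyloxy)benzoate | CC(=O)O[C@H](/C=C/CCCCCCC[C@@H](C)OC(C)=O)Cc1cc(OCc2ccccc2)cc(OCc2ccccc2)c1C(=O)OCc1ccccc1 | intermediate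
12 | 2-[(2R,12R)-2,12-bis(acetyloxy)tridecyl]-4,6-dihydroxybenzoic acid | CC(=O)O[C@H](CCCCCCCCC[C@@H](C)OC(C)=O)Cc1cc(O)cc(O)c1C(=O)O | target

**Step count and risks**

Total steps: 6. Longest linear sequence: 5 (steps 1, 2, 3, 5, 6; step 4 is the side branch).

The three steps most likely to fail:

Step 3 (the proposed new reaction). The risks are low enantioselectivity, the linear acetate, a 1-aryl-1,3-diene from β-hydride elimination of the π-allyl complex, and palladation of the electron-rich arene. The C2 epimer cannot be removed after step 5, so 5 must be brought to high ee (crystallisation or chiral-phase chromatography) before use. The fallback uses known chemistry, sets out from 2 and comes back at 5. Lateral lithiation as in step 2 gives 3, which is alkylated with 3-bromo-1-(trimethylsilyl)prop-1-yne (THF, −78 °C) to benzyl 2,4-bis(benzyloxy)-6-[4-(trimethylsilyl)but-3-yn-1-yl]benzoate F1. Bu4NF buffered with AcOH in THF removes silicon to give benzyl 2,4-bis(benzyloxy)-6-(but-3-yn-1-yl)benzoate F2. The known rhodium-catalysed redox-neutral coupling of terminal alkynes with carboxylic acids ([Rh(cod)Cl]2, a DIOP-type chiral bisphosphine, AcOH, 1,2-dichloroethane, 70 °C) isomerises F2 in the flask to benzyl 2,4-bis(benzyloxy)-6-(buta-2,3-dien-1-yl)benzoate F3 and adds acetic acid at the substituted allene terminus to give the branched allylic acetate 5.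

Step 5 (cross-metathesis). The risks are slow turnover at the hindered allylic acetate, homodimer of 10 dominating, and alkene migration. The fallback replaces metathesis by a Julia–Kocienski olefination, sets out from 5 and 10 and comes back at 11. Ozonolysis of 10 with reductive work-up (O3, CH2Cl2/MeOH, −78 °C; NaBH4, 0 °C) gives (2R)-10-hydroxydecan-2-yl acetate F4. A Mitsunobu reaction with 1-phenyl-1H-tetrazole-5-thiol (PPh3, DIAD, THF) gives (2R)-10-[(1-phenyl-1H-tetrazol-5-yl)sulfanyl]decan-2-yl acetate F5. Oxidation ((NH4)6Mo7O24, H2O2, EtOH) gives (2R)-10-[(1-phenyl-1H-tetrazol-5-yl)sulfonyl]decan-2-yl acetate F6. Oxidative cleavage of the vinyl group of 5 (OsO4 cat., NaIO4, 2,6-lutidine, dioxane/H2O) gives benzyl 2-[(2S)-2-(acetyloxy)-3-oxopropyl]-4,6-bis(benzyloxy)benzoate F7. KN(SiMe3)2 is then added to a mixture of F6 and F7 in DME at −60 °C to give the E alkene 11; the low temperature and the pre-mixed partners limit epimerisation and acetyl migration at the α-acetoxy aldehyde.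

Step 6 (hydrogenation/hydrogenolysis). The risk is hydrogenolysis of the allylic C2–O bond on palladium before the alkene is saturated. The fallback separates the two events, sets out from 11 and comes back at 12. Diimide generated from 2-nitrobenzenesulfonylhydrazide and Et3N (CH2Cl2, rt) reduces only the C=C bond, with no metal and hence no allylic ionisation, to give benzyl 2-[(2R,12R)-2,12-bis(acetyloxy)tridecyl]-4,6-bis(benzyloxy)benzoate F8. Hydrogenolysis of F8 (H2, Pd(OH)2/C, EtOAc, rt) then gives 12.

**Further compounds**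

F1 | step 3 | benzyl 2,4-bis(benzyloxy)-6-[4-(trimethylsilyl)but-3-yn-1-yl]benzoate | C[Si](C)(C)C#CCCc1cc(OCc2ccccc2)cc(OCc2ccccc2)c1C(=O)OCc1ccccc1
F2 | step 3 | benzyl 2,4-bis(benzyloxy)-6-(but-3-yn-1-yl)benzoate | C#CCCc1cc(OCc2ccccc2)cc(OCc2ccccc2)c1C(=O)OCc1ccccc1
F3 | step 3 | benzyl 2,4-bis(benzyloxy)-6-(buta-2,3-dien-1-yl)benzoate | C=C=CCc1cc(OCc2ccccc2)cc(OCc2ccccc2)c1C(=O)OCc1ccccc1
F4 | step 5 | (2R)-10-hydroxydecan-2-yl acetate | OCCCCCCCC[C@@H](C)OC(C)=O
F5 | step 5 | (2R)-10-[(1-phenyl-1H-tetrazol-5-yl)sulfanyl]decan-2-yl acetate | CC(=O)O[C@H](C)CCCCCCCCSc1nnnn1-c1ccccc1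
F6 | step 5 | (2R)-10-[(1-phenyl-1H-tetrazol-5-yl)sulfonyl]decan-2-yl acetate | CC(=O)O[C@H](C)CCCCCCCCS(=O)(=O)c1nnnn1-c1ccccc1
F7 | step 5 | benzyl 2-[(2S)-2-(acetyloxy)-3-oxopropyl]-4,6-bis(benzyloxy)benzoate | CC(=O)O[C@H](C=O)Cc1cc(OCc2ccccc2)cc(OCc2ccccc2)c1C(=O)OCc1ccccc1
F8 | step 6 | benzyl 2-[(2R,12R)-2,12-bis(acetyloxy)tridecyl]-4,6-bis(benzyloxy)benzoate | CC(=O)O[C@H](CCCCCCCCC[C@@H](C)OC(C)=O)Cc1cc(OCc2ccccc2)cc(OCc2ccccc2)c1C(=O)OCc1ccccc1
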